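## The problem

Compound 22 is a bicyclo[3.3.1]nonane: a cyclohexane ring B (C9, C5, C6, C7, C8, C1) is spanned 1,3 by the bridge C2–C3=C4, which completes the cyclohexene ring A (C9, C1 to C5). The numbering used throughout is: C1 methyl-bearing bridgehead, C2 methylene, C3=C4 enal alkene with formyl carbon C4′ on C4, C5 formyl-bearing bridgehead (formyl carbon C5′), C6 carbon with the side chain (first side-chain carbon C1′), C7 and C8 methylenes, C9 acetoxy bridge. Both bridgeheads are quaternary and C5 lies next to the tertiary C6, so two all-carbon quaternary centres must be built on either side of one carbonyl-level carbon without loss of regiocontrol. Of the five stereocentres (1R, 5R, 6S, 9R, 1′R), C1′ is acyclic and is best bought, and C6 must be set against C1′ by a catalyst. C6 can then control C1 (1,4 across ring B) and C5 (vicinal), and C9 is decided last by the two unlike faces of the bridging carbonyl (the acetate lies over ring B). The fragile parts are: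
- the vicinal ene-dialdehyde, because a half-oxidised 1,4-diol closes to a lactol that is oxidised to a lactone;
- the acetate on a hindered carbinol 1,3 to the C5′ oxygen (hydride, base, acyl migration);
- the trisubstituted side-chain alkene (no ozone, peracid, hydrogenation or strong acid);
- any free β-hydroxymethyl ketone at C5 (retro-aldol).

The feature that opens the structure is that C4 carries the ester-level carbon C4′ and is bonded to C3. With an oxygen returned to C3, the C3–C4 bond is that of a cyclic β-keto ester, its two ends sit on acetate arms that are 1,3-diaxial on ring B, and the C9 carbonyl between two quaternary carbons cannot enolise.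

## Retrosynthesis

**22 ⇒ 21 (both C–H/C=O of the formyl groups).** No skeletal bond is cut. Both formyl groups are traced together to the ene-1,4-diol acetate 21. Oxidising C4′ first and C5′ later would pass through a γ-hydroxy enal whose hydroxymethyl and formyl groups are eclipsed on C5 and C4 and would close to a lactol. A double Swern oxidation never holds a free hydroxy aldehyde. The forward step must oxidise two primary alcohols and spare an acetate.

**21 ⇒ 20 ⇒ 19 ⇒ 18 (O–Si and O–acyl bonds).** The acetate must be on C9 before the oxidation, and C9 is the least reactive of three hydroxyls. Diol 21 therefore comes from bis-silyl ether 20, 20 from alcohol 19 by acetylation, and 19 from diol 18 by silylating the primary allylic hydroxyl. The forward steps need only discriminate a primary alcohol from a doubly neopentyl secondary one.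

**18 ⇒ 17 (C9–H and C4′–H).** The C9 carbinol and the allylic alcohol both come from keto enoate 17 with one hydride reagent. The reduction is placed after the bicycle exists on purpose. In a monocyclic ring-B ketone hydride would enter anti to the two axial arms and give the alcohol cis to them, which is the wrong epimer and would lactonise. In 17 the ring-A face of C9 is the open one, which is the face required.

**17 ⇒ 16 ⇒ 15 (C3–H back to C3–O).** The enoate is drawn from the enol triflate 16 of β-keto ester 15. This adds the one oxygen the target lacks, but it places the alkene at C3=C4 without any regiochemical choice, since C3 can only enolise productively toward the ester-bearing C4.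

**15 ⇒ 14 (C3–C4, key disconnection).** Cutting C3–C4 opens ring A to the monocyclic ketone 14 with a methyl acetate arm on C1 and a tert-butyl acetate arm on C5. Cutting C2–C3 instead would need an acyl anion, and cutting C4–C5 or C1–C2 would have to create a quaternary bridgehead in the ring-closing step. The C3–C4 cut leaves both quaternary centres in a simple cyclohexanone. The forward reaction must condense in one direction only, which the tert-butyl ester provides.

**14 ⇒ 13 ⇒ 12 (C5–C5′).** The silyloxymethyl group is removed as formaldehyde. It is introduced last at C5 because the second substituent enters anti to the C6 side chain, and C5′ is the group that must be trans to it. The precursor 12 has one stereocentre fewer, and its C5 configuration is irrelevant.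

**12 ⇒ 10 + 11 (C5–C4).** The tert-butyl acetate arm is an enolate alkylation with tert-butyl bromoacetate 11. In keto ester 10 the C1 side is already quaternary, so the ketone can only enolise toward C5.

**10 ⇒ 7 + 8 (C1–C2).** The methyl acetate arm and the C1 quaternary centre come from reductive alkylation of enone 7 with methyl bromoacetate 8. The enone fixes the enolate at C1, and the equatorial C6 side chain, 1,4 to C1, directs axial alkylation to the cis face. C1 is made quaternary before C5 because an axial group at C5 would later turn the electrophile to the wrong face of C1.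

**7 ⇒ 4 + 5 (C5–C6 and C1=C8).** Ring B is opened to the enal 4 and tert-butyl 3-oxopentanoate 5. The keto ester supplies C5, C9, C1 and the C1 methyl group; the ester is lost after it has directed the Michael addition. C6 is the only stereocentre formed and is set by the amine catalyst.

**4 ⇒ 3 ⇒ 1 (C7–C8 and the C6=C7 unsaturation).** The enal is (R)-citronellal 1 extended by one carbon (via enol ether 2 to aldehyde 3) and dehydrogenated. C2 of 1 becomes C6 and C3 of 1 is C1′, so the side-chain stereocentre is bought and is never α to a carbonyl.

## Roads not taken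

**Alternative 1:** The cut is at both ring bonds of C1 (C1–C2 and C1–C8), which unravels the bicycle to the open-chain ethyl ketone A1. In the forward step two equivalents of KN(SiMe3)2 would be used. The C1 enolate first displaces the E-allylic bromide (ring A, 6-exo-tet), is regenerated at the now tertiary C1 and displaces the primary iodide (ring B, 6-exo-tet) to give A2.
- Merits: both rings and the C1 quaternary centre form in one flask, and C1 is fixed by the geometry of the bridge. A2 already has the C3=C4 alkene and both C4′ and C5′ at the alcohol level, so no oxygen is put on C3 and removed again. About four steps would remain after A2, against seven in the chosen plan.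
- Weak points: the quaternary C5 of A1, vicinal to C6 and C1′, must be built in an open chain where no ring tells the faces apart. The E-allylic bromide invites SN2′ attack and O-alkylation. The second closure asks a hindered tertiary α-carbon to reach a primary iodide with the C6 chain forced axial, and E2 loss of HI is the easy escape.
- Comparison: Alternative 1 is better in ring-forming economy and endgame length. The chosen plan sets against this that every stereocentre is made on a six-membered ring by a reaction of known bias, and that 14 is reached in seven steps, fewer than any realistic route to A1.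

**Alternative 2:** The cut is at C5–C6 and C1–C8: ring B is annulated onto a preformed ring A, the keto ester A3, with the same enal 4 that the chosen route uses. In the forward step a secondary amine activates 4 as its iminium ion, C5 of A3 adds to C6, and the C1 enol of the C9 ketone then adds to the freed C8 aldehyde to give A4.
- Merits: it is the most convergent road. C5 and C6 are set in one catalytic step, C5′ arrives as an ester, C4′ is already an alcohol, and no two arms need differentiating.
- Weak points: the anion of A3 is ambident (C5 or, through the alkene, C3). A quaternary centre must form at C5 by attack on a β-branched enal, and the C5/C6 relationship depends on the approach of two prochiral partners, of which the catalyst controls one. The aldol must close a bridged ring through an axial enol and is reversible, so the sequence may stop at the Michael adduct. A4 carries a superfluous C8 hydroxyl whose removal needs a radical deoxygenation (two more steps), since elimination–hydrogenation is excluded by the alkenes. The γ-stereocentre of 4 meets the same amine as in the chosen plan.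
- Comparison: if it worked with the right sense, this road would reach the bicycle in fewer steps and with more convergence, and that advantage is real. The chosen plan pays with linearity but spreads the same problems over separate steps: C5 becomes quaternary with formaldehyde, the smallest electrophile, and the ring closes by a condensation driven by enolate formation.

**Alternative 3:** The cut is at C1–C2, with C2 returned to C9, giving the cis-fused epoxy hydrindenol A5. In the forward step ZnBr2 ionises the C1–C8 epoxide at tertiary C1, C2 migrates from C9 to C1 anti to the breaking C–O bond, and C9 becomes the ketone of A6.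
- Merits: it is the only road that makes the C1 quaternary centre without an enolate alkylation, and it does so stereospecifically. A fused five-membered ring is easier to build than a bridge, and a hydroxyl-directed epoxidation would place the epoxide on the needed face.
- Weak points: C9 carries two candidates for migration, C2 and the quaternary C5. The more substituted C5 has the higher intrinsic aptitude, and its shift would contract ring B. The Lewis acid meets an allylic silyl ether and a cation-prone side-chain alkene. A5 has five stereocentres including a tertiary carbinol, and A6 again has an extra C8 hydroxyl.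
- Comparison: it is better than the chosen plan only in how C1 is made. It is the longest road and its key step has a built-in competing migration, whereas the chosen plan makes C1 in one alkylation under a 1,4-bias with close analogy.

Key step: step 8

Assumption: the sense of induction at C6 in step 3 is taken from the usual shielding model of E-iminium ions of diarylprolinol silyl ethers (attack anti to the diaryl(silyloxy)methyl group); if it proves opposite, the enantiomeric catalyst is used with no other change.

## Route

Step 1
Reactants: 1 (R)-citronellal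
Product: 3 (4R)-4,8-dimethylnon-7-enal, via methyl enol ether 2 (not isolated)
Conditions: Ph3P(CH2OMe)Cl, KOt-Bu, THF, 0 °C to rt; crude enol ether, 2 M HCl, THF, rt
Reagents that add atoms: (methoxymethyl)triphenylphosphonium chloride, COC[P+](c1ccccc1)(c1ccccc1)c1ccccc1.[Cl-]; water, O
Why: Wittig methoxymethylenation and acid hydrolysis of the enol ether is the standard one-carbon homologation of an aldehyde; the stereocentre of 1 is β to the carbonyl and is not touched.

Step 2
Reactants: 3 (4R)-4,8-dimethylnon-7-enal
Product: 4 (2E,4R)-4,8-dimethylnona-2,7-dienal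
Conditions: 2-iodoxybenzoic acid (IBX, 1.3 equiv), DMSO/PhF, 65 °C
Reagents that add atoms: none
Why: IBX dehydrogenation of an aldehyde through its enol gives the conjugated E-enal; the stereocentre becomes γ and is not involved as long as oxidant and temperature are limited so that no second dehydrogenation follows.

Step 3
Reactants: 4 (2E,4R)-4,8-dimethylnona-2,7-dienal; 5 tert-butyl 3-oxopentanoate
Product: 7 (5R)-2-methyl-5-[(2R)-6-methylhept-5-en-2-yl]cyclohex-2-en-1-one, via Michael adduct 6 (not isolated)
Conditions: (S)-2-{bis[3,5-bis(trifluoromethyl)phenyl](trimethylsilyloxy)methyl}pyrrolidine (10 mol%), PhCO2H (10 mol%), toluene, 0 °C to rt; then p-TsOH·H2O (20 mol%), toluene, 80 °C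
Reagents that add atoms: none
Why: Iminium-catalysed Michael addition of a β-keto ester to an enal, then acid-induced intramolecular aldol condensation with loss of the tert-butyl ester and decarboxylation (organocatalytic Robinson-type annulation). The catalyst shields one face of the E-iminium ion so that C5 adds to C6 from the open face, which sets C6; C1′ is carried from 1.

Step 4
Reactants: 7 (5R)-2-methyl-5-[(2R)-6-methylhept-5-en-2-yl]cyclohex-2-en-1-one; 8 methyl bromoacetate
Product: 10 methyl 2-[(1R,4R)-1-methyl-4-[(2R)-6-methylhept-5-en-2-yl]-2-oxocyclohexyl]acetate, via lithium enolate 9 (not isolated)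
Conditions: LiBH(s-Bu)3 (1.05 equiv), THF, −78 °C; then BrCH2CO2Me, DMPU, −78 to 0 °C
Reagents that add atoms: none
Why: Reductive alkylation of an enone: conjugate hydride addition gives the C1 enolate regiospecifically. It is alkylated axially on the half-chair with the C6 side chain equatorial, which places the acetate arm cis to the side chain (1,4), as in alkylations of dihydrocarvone-type enolates.

Step 5
Reactants: 10 methyl 2-[(1R,4R)-1-methyl-4-[(2R)-6-methylhept-5-en-2-yl]-2-oxocyclohexyl]acetate; 11 tert-butyl bromoacetate
Product: 12 tert-butyl 2-[(1S,3R,6S)-3-(2-methoxy-2-oxoethyl)-3-methyl-6-[(2R)-6-methylhept-5-en-2-yl]-2-oxocyclohexyl]acetate (major C5 epimer; the minor one converges in step 6)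
Conditions: LiN(i-Pr)2 (1.05 equiv), THF, −78 °C; then BrCH2CO2t-Bu, DMPU, −78 to −30 °C
Reagents that add atoms: none
Why: Kinetic ketone enolate alkylation; C1 is quaternary, so the only ketone enolate is toward C5, and its protons are removed faster than those of the neopentyl ester methylene. The configuration formed at C5 does not matter because C5 is enolised again in step 6.

Step 6
Reactants: 12 tert-butyl 2-[(1S,3R,6S)-3-(2-methoxy-2-oxoethyl)-3-methyl-6-[(2R)-6-methylhept-5-en-2-yl]-2-oxocyclohexyl]acetate
Product: 13 tert-butyl 2-[(1R,3R,6S)-1-(hydroxymethyl)-3-(2-methoxy-2-oxoethyl)-3-methyl-6-[(2R)-6-methylhept-5-en-2-yl]-2-oxocyclohexyl]acetate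
Conditions: LiN(SiMe3)2 (1.1 equiv), THF, −78 to −40 °C; CH2O (gas, from cracked paraformaldehyde), −78 °C; AcOH, −78 °C
Reagents that add atoms: formaldehyde, C=O
Why: Aldol addition of a ketone enolate to monomeric formaldehyde; under equilibrating silazide conditions the enolate rests on the ketone, which is far more acidic than either ester methylene. In the tetrasubstituted enolate the C6 side chain turns pseudo-axial to escape allylic 1,2-strain, and formaldehyde adds to C5 anti to it, so C5′ ends trans and the acetate arm cis to the side chain.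

Step 7
Reactants: 13 tert-butyl 2-[(1R,3R,6S)-1-(hydroxymethyl)-3-(2-methoxy-2-oxoethyl)-3-methyl-6-[(2R)-6-methylhept-5-en-2-yl]-2-oxocyclohexyl]acetate
Product: 14 tert-butyl 2-[(1R,3R,6S)-1-{[(tert-butyldimethylsilyl)oxy]methyl}-3-(2-methoxy-2-oxoethyl)-3-methyl-6-[(2R)-6-methylhept-5-en-2-yl]-2-oxocyclohexyl]acetate
Conditions: TBSCl, imidazole, DMF, rt
Reagents that add atoms: tert-butyldimethylsilyl chloride, CC(C)(C)[Si](C)(C)Cl
Why: Silylation of a primary alcohol; it blocks retro-aldol loss of formaldehyde and lactonisation onto the tert-butyl ester before the base treatment of step 8.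

Step 8
Reactants: 14 tert-butyl 2-[(1R,3R,6S)-1-{[(tert-butyldimethylsilyl)oxy]methyl}-3-(2-methoxy-2-oxoethyl)-3-methyl-6-[(2R)-6-methylhept-5-en-2-yl]-2-oxocyclohexyl]acetate
Product: 15 tert-butyl (1R,5S,6S)-5-{[(tert-butyldimethylsilyl)oxy]methyl}-3-hydroxy-1-methyl-6-[(2R)-6-methylhept-5-en-2-yl]-9-oxobicyclo[3.3.1]non-3-ene-4-carboxylate (target numbering; enol form of the β-keto ester)
Conditions: KOt-Bu (2.2 equiv), THF (0.02 M), 0 °C to rt; AcOH
Reagents that add atoms: none
Why: Dieckmann condensation. KOt-Bu deprotonates both ester methylenes reversibly, but only the C4 enolate of the tert-butyl acetate arm has a reactive partner: it adds to the methyl ester carbonyl C3 on the C1 arm and methoxide leaves, a 6-(enolexo)-exo-trig closure of ring A. The opposite mode would need the C2 enolate to attack the tert-butyl ester carbonyl, which is shielded and has the poorer leaving group, so the ester ends on C4 and not on C2. The closest known reaction type is the Dieckmann cyclisation of cis-1,3-cyclohexanediacetates to bicyclo[3.3.1]nonan-3-one-2-carboxylates, made one-directional by a tert-butyl ester. No stereocentre is created; the step needs the two arms cis, which steps 4 to 6 provide, and the chair of ring B that holds both arms axial also keeps the C6 side chain equatorial. The C9 ketone lies between two quaternary carbons, cannot enolise and could only form three-membered rings with either enolate, so it stays out, and no centre of 14 can epimerise. The product is deprotonated between C3 and C4′ as it forms, which pulls the equilibrium to 15 and protects it from retro-Claisen opening by methoxide. High dilution suppresses intermolecular Claisen condensation.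

Step 9
Reactants: 15 tert-butyl (1R,5S,6S)-5-{[(tert-butyldimethylsilyl)oxy]methyl}-3-hydroxy-1-methyl-6-[(2R)-6-methylhept-5-en-2-yl]-9-oxobicyclo[3.3.1]non-3-ene-4-carboxylate
Product: 16 tert-butyl (1R,5S,6S)-5-{[(tert-butyldimethylsilyl)oxy]methyl}-1-methyl-6-[(2R)-6-methylhept-5-en-2-yl]-9-oxo-3-[(trifluoromethanesulfonyl)oxy]bicyclo[3.3.1]non-3-ene-4-carboxylate
Conditions: Tf2O, i-Pr2NEt, CH2Cl2, −78 °C
Reagents that add atoms: trifluoromethanesulfonic anhydride, O=S(=O)(OS(=O)(=O)C(F)(F)F)C(F)(F)F
Why: O-Triflation of a β-keto ester enol; the conjugated enol toward C4 is the one present, so the alkene is fixed at C3=C4, and the C9 ketone has no enol to compete.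

Step 10
Reactants: 16 tert-butyl (1R,5S,6S)-5-{[(tert-butyldimethylsilyl)oxy]methyl}-1-methyl-6-[(2R)-6-methylhept-5-en-2-yl]-9-oxo-3-[(trifluoromethanesulfonyl)oxy]bicyclo[3.3.1]non-3-ene-4-carboxylate
Product: 17 tert-butyl (1R,5S,6S)-5-{[(tert-butyldimethylsilyl)oxy]methyl}-1-methyl-6-[(2R)-6-methylhept-5-en-2-yl]-9-oxobicyclo[3.3.1]non-3-ene-4-carboxylate
Conditions: Pd(OAc)2 (5 mol%), PPh3 (10 mol%), HCO2H, Et3N, DMF, 60 °C
Reagents that add atoms: none
Why: Palladium-catalysed formate reduction of a vinyl triflate: oxidative addition to zerovalent palladium, formate exchange, decarboxylation to the palladium hydride and C–H reductive elimination. Ketone, silyl ether, tert-butyl ester and the side-chain alkene are inert.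

Step 11
Reactants: 17 tert-butyl (1R,5S,6S)-5-{[(tert-butyldimethylsilyl)oxy]methyl}-1-methyl-6-[(2R)-6-methylhept-5-en-2-yl]-9-oxobicyclo[3.3.1]non-3-ene-4-carboxylate
Product: 18 (1R,5S,6S,9R)-5-{[(tert-butyldimethylsilyl)oxy]methyl}-4-(hydroxymethyl)-1-methyl-6-[(2R)-6-methylhept-5-en-2-yl]bicyclo[3.3.1]non-3-en-9-ol
Conditions: i-Bu2AlH (6 equiv), CH2Cl2, −78 to 0 °C; aq. KNaC4H4O6
Reagents that add atoms: none
Why: 1,2-Reduction of the enoate to the allylic alcohol and hydride reduction of the bridging ketone by the same aluminium hydride. Hydride should reach C9 over ring A, where only one axial hydrogen (on C2) and two sp2 carbons flank the carbonyl, rather than over chair ring B with axial hydrogens on C6 and C8; this leaves the hydroxyl over ring B (9R), as the target requires.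

Step 12
Reactants: 18 (1R,5S,6S,9R)-5-{[(tert-butyldimethylsilyl)oxy]methyl}-4-(hydroxymethyl)-1-methyl-6-[(2R)-6-methylhept-5-en-2-yl]bicyclo[3.3.1]non-3-en-9-ol
Product: 19 (1R,5S,6S,9R)-4,5-bis{[(tert-butyldimethylsilyl)oxy]methyl}-1-methyl-6-[(2R)-6-methylhept-5-en-2-yl]bicyclo[3.3.1]non-3-en-9-ol
Conditions: TBSCl (1.1 equiv), imidazole, CH2Cl2, 0 °C
Reagents that add atoms: tert-butyldimethylsilyl chloride, CC(C)(C)[Si](C)(C)Cl
Why: Selective silylation of the primary allylic alcohol; the C9 carbinol between two quaternary carbons does not react under these conditions.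

Step 13
Reactants: 19 (1R,5S,6S,9R)-4,5-bis{[(tert-butyldimethylsilyl)oxy]methyl}-1-methyl-6-[(2R)-6-methylhept-5-en-2-yl]bicyclo[3.3.1]non-3-en-9-ol
Product: 20 (1R,5S,6S,9R)-4,5-bis{[(tert-butyldimethylsilyl)oxy]methyl}-1-methyl-6-[(2R)-6-methylhept-5-en-2-yl]bicyclo[3.3.1]non-3-en-9-yl acetate
Conditions: Ac2O, DMAP (1 equiv), pyridine, 50 °C
Reagents that add atoms: acetic anhydride, CC(=O)OC(C)=O
Why: DMAP-promoted acetylation of a hindered secondary alcohol; forcing conditions are tolerated because it is the only free hydroxyl.

Step 14
Reactants: 20 (1R,5S,6S,9R)-4,5-bis{[(tert-butyldimethylsilyl)oxy]methyl}-1-methyl-6-[(2R)-6-methylhept-5-en-2-yl]bicyclo[3.3.1]non-3-en-9-yl acetate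
Product: 21 (1R,5S,6S,9R)-4,5-bis(hydroxymethyl)-1-methyl-6-[(2R)-6-methylhept-5-en-2-yl]bicyclo[3.3.1]non-3-en-9-yl acetate
Conditions: HF·pyridine, THF/pyridine, 0 °C to rt
Reagents that add atoms: none
Why: Fluoride cleavage of both primary silyl ethers under buffered acidic conditions, which avoid the base-induced 1,3-acetyl shift from O9 to O5′ and leave the acetate intact.

Step 15
Reactants: 21 (1R,5S,6S,9R)-4,5-bis(hydroxymethyl)-1-methyl-6-[(2R)-6-methylhept-5-en-2-yl]bicyclo[3.3.1]non-3-en-9-yl acetate
Product: 22 (1R,5R,6S,9R)-4,5-diformyl-1-methyl-6-[(2R)-6-methylhept-5-en-2-yl]bicyclo[3.3.1]non-3-en-9-yl acetate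
Conditions: (COCl)2, DMSO, CH2Cl2, −78 °C; Et3N, −78 to 0 °C
Reagents that add atoms: none
Why: Swern oxidation of both primary alcohols; both are converted to alkoxysulfonium ions before base is added, so no hydroxy aldehyde is present to close to a lactol and be oxidised to a lactone, the usual way of making vicinal ene-dialdehydes from ene-1,4-diols. C5 is quaternary, so neither aldehyde can epimerise.

## Compound list

1 | (R)-citronellal, (3R)-3,7-dimethyloct-6-enal | O=CC[C@H](C)CCC=C(C)C | starting material
2 | (4R)-1-methoxy-4,8-dimethylnona-1,7-diene (E/Z mixture) | COC=CC[C@H](C)CCC=C(C)C | intermediate (not isolated)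
3 | (4R)-4,8-dimethylnon-7-enal | O=CCC[C@H](C)CCC=C(C)C | intermediate
4 | (2E,4R)-4,8-dimethylnona-2,7-dienal | O=C/C=C/[C@H](C)CCC=C(C)C | intermediate
5 | tert-butyl 3-oxopentanoate | CCC(=O)CC(=O)OC(C)(C)C | starting material
6 | tert-butyl (3S,4R)-4,8-dimethyl-3-(2-oxoethyl)-2-propanoylnon-7-enoate (C2 epimers) | CCC(=O)C(C(=O)OC(C)(C)C)[C@@H](CC=O)[C@H](C)CCC=C(C)C | intermediate (not isolated)
7 | (5R)-2-methyl-5-[(2R)-6-methylhept-5-en-2-yl]cyclohex-2-en-1-one | O=C1C(C)=CC[C@@H]([C@H](C)CCC=C(C)C)C1 | intermediate
8 | methyl bromoacetate | COC(=O)CBr | starting material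
9 | lithium (5R)-2-methyl-5-[(2R)-6-methylhept-5-en-2-yl]cyclohex-1-en-1-olate | [Li+].[O-]C1=C(C)CC[C@@H]([C@H](C)CCC=C(C)C)C1 | intermediate (not isolated)
10 | methyl 2-[(1R,4R)-1-methyl-4-[(2R)-6-methylhept-5-en-2-yl]-2-oxocyclohexyl]acetate | O=C1[C@@](C)(CC(=O)OC)CC[C@@H]([C@H](C)CCC=C(C)C)C1 | intermediate
11 | tert-butyl bromoacetate | CC(C)(C)OC(=O)CBr | starting material
12 | tert-butyl 2-[(1S,3R,6S)-3-(2-methoxy-2-oxoethyl)-3-methyl-6-[(2R)-6-methylhept-5-en-2-yl]-2-oxocyclohexyl]acetate (major C5 epimer) | O=C1[C@@](C)(CC(=O)OC)CC[C@@H]([C@H](C)CCC=C(C)C)[C@@H]1CC(=O)OC(C)(C)C | intermediate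
13 | tert-butyl 2-[(1R,3R,6S)-1-(hydroxymethyl)-3-(2-methoxy-2-oxoethyl)-3-methyl-6-[(2R)-6-methylhept-5-en-2-yl]-2-oxocyclohexyl]acetate | O=C1[C@@](C)(CC(=O)OC)CC[C@@H]([C@H](C)CCC=C(C)C)[C@@]1(CO)CC(=O)OC(C)(C)C | intermediate
14 | tert-butyl 2-[(1R,3R,6S)-1-{[(tert-butyldimethylsilyl)oxy]methyl}-3-(2-methoxy-2-oxoethyl)-3-methyl-6-[(2R)-6-methylhept-5-en-2-yl]-2-oxocyclohexyl]acetate | O=C1[C@@](C)(CC(=O)OC)CC[C@@H]([C@H](C)CCC=C(C)C)[C@@]1(CO[Si](C)(C)C(C)(C)C)CC(=O)OC(C)(C)C | intermediate
15 | tert-butyl (1R,5S,6S)-5-{[(tert-butyldimethylsilyl)oxy]methyl}-3-hydroxy-1-methyl-6-[(2R)-6-methylhept-5-en-2-yl]-9-oxobicyclo[3.3.1]non-3-ene-4-carboxylate | O=C1[C@@]2(C)CC(O)=C(C(=O)OC(C)(C)C)[C@]1(CO[Si](C)(C)C(C)(C)C)[C@H]([C@H](C)CCC=C(C)C)CC2 | intermediate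
16 | tert-butyl (1R,5S,6S)-5-{[(tert-butyldimethylsilyl)oxy]methyl}-1-methyl-6-[(2R)-6-methylhept-5-en-2-yl]-9-oxo-3-[(trifluoromethanesulfonyl)oxy]bicyclo[3.3.1]non-3-ene-4-carboxylate | O=C1[C@@]2(C)CC(OS(=O)(=O)C(F)(F)F)=C(C(=O)OC(C)(C)C)[C@]1(CO[Si](C)(C)C(C)(C)C)[C@H]([C@H](C)CCC=C(C)C)CC2 | intermediate
17 | tert-butyl (1R,5S,6S)-5-{[(tert-butyldimethylsilyl)oxy]methyl}-1-methyl-6-[(2R)-6-methylhept-5-en-2-yl]-9-oxobicyclo[3.3.1]non-3-ene-4-carboxylate | O=C1[C@@]2(C)CC=C(C(=O)OC(C)(C)C)[C@]1(CO[Si](C)(C)C(C)(C)C)[C@H]([C@H](C)CCC=C(C)C)CC2 | intermediate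
18 | (1R,5S,6S,9R)-5-{[(tert-butyldimethylsilyl)oxy]methyl}-4-(hydroxymethyl)-1-methyl-6-[(2R)-6-methylhept-5-en-2-yl]bicyclo[3.3.1]non-3-en-9-ol | O[C@@H]1[C@@]2(C)CC=C(CO)[C@]1(CO[Si](C)(C)C(C)(C)C)[C@H]([C@H](C)CCC=C(C)C)CC2 | intermediate
19 | (1R,5S,6S,9R)-4,5-bis{[(tert-butyldimethylsilyl)oxy]methyl}-1-methyl-6-[(2R)-6-methylhept-5-en-2-yl]bicyclo[3.3.1]non-3-en-9-ol | O[C@@H]1[C@@]2(C)CC=C(CO[Si](C)(C)C(C)(C)C)[C@]1(CO[Si](C)(C)C(C)(C)C)[C@H]([C@H](C)CCC=C(C)C)CC2 | intermediate
20 | (1R,5S,6S,9R)-4,5-bis{[(tert-butyldimethylsilyl)oxy]methyl}-1-methyl-6-[(2R)-6-methylhept-5-en-2-yl]bicyclo[3.3.1]non-3-en-9-yl acetate | CC(=O)O[C@@H]1[C@@]2(C)CC=C(CO[Si](C)(C)C(C)(C)C)[C@]1(CO[Si](C)(C)C(C)(C)C)[C@H]([C@H](C)CCC=C(C)C)CC2 | intermediate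
21 | (1R,5S,6S,9R)-4,5-bis(hydroxymethyl)-1-methyl-6-[(2R)-6-methylhept-5-en-2-yl]bicyclo[3.3.1]non-3-en-9-yl acetate | CC(=O)O[C@@H]1[C@@]2(C)CC=C(CO)[C@]1(CO)[C@H]([C@H](C)CCC=C(C)C)CC2 | intermediate
22 | (1R,5R,6S,9R)-4,5-diformyl-1-methyl-6-[(2R)-6-methylhept-5-en-2-yl]bicyclo[3.3.1]non-3-en-9-yl acetate | CC(=O)O[C@@H]1[C@@]2(C)CC=C(C=O)[C@]1(C=O)[C@H]([C@H](C)CCC=C(C)C)CC2 | target

## Step count and least certain steps

Total: 15 steps. Longest linear sequence: 15 steps from 1 (5, 8 and 11 are commercial and enter directly).

**Step 8 (key step).** The likely failure is incomplete or reversible closure with erosion of regiocontrol. The nucleophilic carbon C4 is neopentyl and must reach C3 with both arms axial, methoxide can reopen the β-keto ester before it is deprotonated, and long exposure lets transesterification and intermolecular Claisen condensation compete. The fallback makes the acylation irreversible. Setting out from 14, the methyl ester is saponified selectively (LiOH, aqueous THF; the tert-butyl ester and silyl ether stay) to the acid F1. This is activated with 1,1′-carbonyldiimidazole as the acyl imidazolide F2 and treated with LiN(SiMe3)2 at −78 °C. The tert-butyl ester enolate at C4 is then acylated at C3 with loss of imidazolide instead of alkoxide, and the route is rejoined at 15.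

**Step 3.** The likely failures are erosion of the C1′ configuration (γ-deprotonation of the iminium ion of 4 to a dienamine and reprotonation), a mismatched catalyst/substrate pair lowering the selectivity at C6, and acid damage to the side-chain alkene in the second stage. The fallback avoids amine activation of the enal. Setting out from 4:
- EtMgBr gives the allylic alcohol F3, and MnO2 oxidises it to the ethyl enone F4;
- rhodium-catalysed conjugate addition of potassium vinyltrifluoroborate ([Rh(OH)(cod)]2 with the enantiomer of BINAP that delivers the vinyl group to the required face) sets C6 in the vinyl ketone F5;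
- hydroboration of the vinyl group with 9-borabicyclo[3.3.1]nonane and oxidative work-up gives the hydroxy ketone F6 (any ketone reduction is corrected in the next oxidation);
- Dess–Martin periodinane gives the keto aldehyde F7, and aldol condensation (p-TsOH, toluene) returns to the route at 7.

**Step 6.** The likely failures are enolisation at an ester methylene instead of C5 (leading to Claisen-type condensation), insufficient facial bias at C5, and retro-aldol loss of formaldehyde or lactonisation of 13 onto the tert-butyl ester during work-up. The fallback replaces the metal enolate by a regiodefined enol ether and a Lewis-acid aldol. Setting out from 12, the trimethylsilyl enol ether F8 is formed under equilibrating conditions (Me3SiCl, Et3N, DMF, 80 °C; only the ketone is silylated). It is then treated with aqueous formaldehyde and catalytic Sc(OTf)3 in THF/water (Mukaiyama aldol), which gives the hydroxymethyl ketone under near-neutral conditions and returns to the route at 13.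

**Step 11.** The likely failure is poor facial selectivity at C9, since both faces are flanked by quaternary bridgeheads and the difference rests on one axial hydrogen and the flattened ring A. The fallback separates the stereodefining reduction from the ester reduction. Setting out from 18 as the mixture of C9 epimers, the mixture is silylated as in step 12 and the C9 carbinols are oxidised with Dess–Martin periodinane to the bis-silyl ketone F9, which has no conjugate acceptor left. F9 is reduced with the bulkiest hydride, LiBH(s-Bu)3 at −78 °C, which can only approach over ring A, and the route is rejoined at 19.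

## Further compounds

F1 | step 8 | carboxylic acid of 14 (CO2H in place of CO2Me on the C1 arm) | O=C1[C@@](C)(CC(=O)O)CC[C@@H]([C@H](C)CCC=C(C)C)[C@@]1(CO[Si](C)(C)C(C)(C)C)CC(=O)OC(C)(C)C
F2 | step 8 | acyl imidazolide of F1 | O=C1[C@@](C)(CC(=O)n2ccnc2)CC[C@@H]([C@H](C)CCC=C(C)C)[C@@]1(CO[Si](C)(C)C(C)(C)C)CC(=O)OC(C)(C)C
F3 | step 3 | (4E,6R)-6,10-dimethylundeca-4,9-dien-3-ol (C3 epimers) | CCC(O)/C=C/[C@H](C)CCC=C(C)C
F4 | step 3 | (4E,6R)-6,10-dimethylundeca-4,9-dien-3-one | CCC(=O)/C=C/[C@H](C)CCC=C(C)C
F5 | step 3 | (5S,6R)-5-ethenyl-6,10-dimethylundec-9-en-3-one | CCC(=O)C[C@@H](C=C)[C@H](C)CCC=C(C)C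
F6 | step 3 | (5R,6R)-5-(2-hydroxyethyl)-6,10-dimethylundec-9-en-3-one | CCC(=O)C[C@@H](CCO)[C@H](C)CCC=C(C)C
F7 | step 3 | (3R)-3-[(2R)-6-methylhept-5-en-2-yl]-5-oxoheptanal | CCC(=O)C[C@@H](CC=O)[C@H](C)CCC=C(C)C
F8 | step 6 | trimethylsilyl enol ether of 12 (C9–O–SiMe3, C9=C5) | C[Si](C)(C)OC1=C(CC(=O)OC(C)(C)C)[C@H]([C@H](C)CCC=C(C)C)CC[C@]1(C)CC(=O)OC
F9 | step 11 | (1R,5S,6S)-4,5-bis{[(tert-butyldimethylsilyl)oxy]methyl}-1-methyl-6-[(2R)-6-methylhept-5-en-2-yl]bicyclo[3.3.1]non-3-en-9-one | O=C1[C@@]2(C)CC=C(CO[Si](C)(C)C(C)(C)C)[C@]1(CO[Si](C)(C)C(C)(C)C)[C@H]([C@H](C)CCC=C(C)C)CC2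
A1 | alternative 1 | open-chain ethyl ketone: C5 bears CH2OTBS, the E-alkenyl arm C4(CH2OTBS)=C3H–C2H2Br and C6 with the side chain and a 2-iodoethyl arm | CCC(=O)[C@](CO[Si](C)(C)C(C)(C)C)(/C(CO[Si](C)(C)C(C)(C)C)=C\CBr)[C@@H](CCI)[C@H](C)CCC=C(C)C
A2 | alternative 1 | 4,5-bis(silyloxymethyl)bicyclo[3.3.1]non-3-en-9-one (target numbering) | O=C1[C@@]2(C)CC=C(CO[Si](C)(C)C(C)(C)C)[C@]1(CO[Si](C)(C)C(C)(C)C)[C@H]([C@H](C)CCC=C(C)C)CC2
A3 | alternative 2 | methyl 2-{[(tert-butyldimethylsilyl)oxy]methyl}-5-methyl-6-oxocyclohex-2-ene-1-carboxylate (stereoisomer mixture; both centres are enolised in the step) | O=C1C(C)CC=C(CO[Si](C)(C)C(C)(C)C)C1C(=O)OC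
A4 | alternative 2 | 8-hydroxy bicyclic keto ester (C8 shown as one epimer) | O=C1[C@@]2(C)CC=C(CO[Si](C)(C)C(C)(C)C)[C@]1(C(=O)OC)[C@H]([C@H](C)CCC=C(C)C)C[C@@H]2O
A5 | alternative 3 | cis-fused epoxy hydrindenol: C9 tertiary alcohol bonded to C2, C1–C8 epoxide syn to the hydroxyl, C1 methyl, silyl ethers at C4′ and C5′ | O[C@@]12CC=C(CO[Si](C)(C)C(C)(C)C)[C@]1(CO[Si](C)(C)C(C)(C)C)[C@H]([C@H](C)CCC=C(C)C)C[C@H]1O[C@@]21C
A6 | alternative 3 | 8-hydroxy-4,5-bis(silyloxymethyl)bicyclo[3.3.1]non-3-en-9-one (target numbering) | O=C1[C@@]2(C)CC=C(CO[Si](C)(C)C(C)(C)C)[C@]1(CO[Si](C)(C)C(C)(C)C)[C@H]([C@H](C)CCC=C(C)C)C[C@H]2O
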